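The cyclohexane ring is cut into a four-carbon and a two-carbon unit: the ring CH2–CH2–CH(CH3)–C(CH3)(CH2-indolyl) segment becomes a (Z)-configured 1,1,2-trisubstituted diene carrying the indole, and the ring carbon bearing the isopropylidene together with its CH neighbour becomes the activated double bond of 4-methylpenta-2,3-dienal. The key step exploits the exocyclic tetrasubstituted C=C on the ring, which is read as the untouched distal π-bond of a 1,1-dimethylallene. One catalytic enantioselective Diels–Alder reaction joins the two fragments, closes the six-membered ring, sets the quaternary carbon and the adjacent CH stereocentre and installs the isopropylidene. Olefination, face-selective hydrogenation and hydrolysis finish the acid.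

Key step: step 8

Remark: the catalyst antipode in step 8 is assigned by analogy with the facial sense expected for boron-bound s-trans 2-enals; if a first run shows the opposite sense, the (S) antipode is used with no other change.

Step 1
Reactants: 1 2,3-dimethylmaleic anhydride
Product: 3 3,4-dimethylfuran-2(5H)-one, via sodium hydroxy carboxylate 2 (not isolated)
Conditions: NaBH4, THF, 0 °C to rt; then 2 M HCl
Reagents that add atoms: none
Why: Hydride reduction of one carbonyl group of the symmetrical cyclic anhydride and acid-promoted lactonisation (anhydride-to-butenolide reduction) should give the butenolide, whose ring holds the two methyl groups cis on the tetrasubstituted alkene.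

Step 2
Reactants: 3 3,4-dimethylfuran-2(5H)-one
Product: 4 3,4-dimethyl-2,5-dihydrofuran-2-ol (racemic lactol)
Conditions: i-Bu2AlH (1.1 equiv), CH2Cl2, −78 °C; aqueous potassium sodium tartrate (KNaC4H4O6)
Reagents that add atoms: none
Why: Partial reduction of a lactone to the lactol at low temperature, with a non-acidic work-up so that the lactol is not dehydrated to 3,4-dimethylfuran.

Step 3
Reactants: 4 3,4-dimethyl-2,5-dihydrofuran-2-ol
Product: 6 (2Z)-2,3-dimethylpenta-2,4-dien-1-ol, via open-chain hydroxy enal 5 (not isolated)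
Conditions: Ph3PCH3Br, KOt-Bu (2.5 equiv each), THF, 0 °C to rt
Reagents that add atoms: methyltriphenylphosphonium bromide, C[P+](c1ccccc1)(c1ccccc1)c1ccccc1.[Br-]
Why: Wittig methylenation of the open hydroxy-aldehyde tautomer of the lactol; the (Z) geometry (CH2OH cis to vinyl) is inherited from the ring.

Step 4
Reactants: 6 (2Z)-2,3-dimethylpenta-2,4-dien-1-ol
Product: 7 (3Z)-5-bromo-3,4-dimethylpenta-1,3-diene
Conditions: CBr4, PPh3, CH2Cl2, 0 °C; used at once
Reagents that add atoms: carbon tetrabromide, BrC(Br)(Br)Br
Why: Appel bromination of the primary allylic alcohol under neutral conditions, which should leave the alkene geometry untouched.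

Step 5
Reactants: 7 (3Z)-5-bromo-3,4-dimethylpenta-1,3-diene; 8 indole
Product: 10 3-[(2Z)-2,3-dimethylpenta-2,4-dien-1-yl]-1H-indole, via indolylmagnesium bromide 9 (not isolated)
Conditions: 8, EtMgBr, Et2O, 0 °C; then 7, Et2O–PhMe, 0 °C to rt
Reagents that add atoms: none
Why: C3-selective alkylation of the indole Grignard reagent by direct SN2 displacement at the primary allylic CH2Br carbon; the tight N–Mg ion pair in a weakly polar medium directs attack to C3 of the indole.

Step 6
Reactants: 10 3-[(2Z)-2,3-dimethylpenta-2,4-dien-1-yl]-1H-indole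
Product: 11 tert-butyl 3-[(2Z)-2,3-dimethylpenta-2,4-dien-1-yl]-1H-indole-1-carboxylate
Conditions: Boc2O, 4-(dimethylamino)pyridine (10 mol %), MeCN, rt
Reagents that add atoms: di-tert-butyl dicarbonate, CC(C)(C)OC(=O)OC(=O)OC(C)(C)C
Why: Nucleophile-catalysed N-acylation (carbamate formation) lowers the nucleophilicity of the indole so that it should tolerate the Lewis acid of the key step.

Step 7
Reactants: 12 3-methylbuta-1,2-diene
Product: 14 4-methylpenta-2,3-dienal, via allenyllithium 13 (not isolated)
Conditions: n-BuLi, THF, −78 to −40 °C; DMF, −78 to 0 °C; cold 1 M HCl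
Reagents that add atoms: N,N-dimethylformamide, CN(C)C=O
Why: Lithiation of the allenic CH2 terminus and Bouveault-type formylation with DMF; the lithium species should react through the allenic carbon because the other terminus is fully substituted.

Step 8
Reactants: 11 tert-butyl 3-[(2Z)-2,3-dimethylpenta-2,4-dien-1-yl]-1H-indole-1-carboxylate; 14 4-methylpenta-2,3-dienal
Product: 15 tert-butyl 3-{[(1S,6R)-6-formyl-1,2-dimethyl-5-(propan-2-ylidene)cyclohex-2-en-1-yl]methyl}-1H-indole-1-carboxylate
Conditions: (R)-3,3-diphenyl-1-(2-methylphenyl)tetrahydro-1H,3H-pyrrolo[1,2-c][1,3,2]oxazaborole·HN(SO2CF3)2 (20 mol %), dienophile in 2.5-fold excess, CH2Cl2, −78 to −40 °C; Et3N quench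
Reagents that add atoms: none
Why: The cationic boron Lewis acid binds the formyl oxygen of 14 and lowers the LUMO of its conjugated C2=C3 bond, which should undergo a concerted but asynchronous normal-demand [4+2] cycloaddition with the s-cis diene of 11: the diene CH2 terminus bonds to the central allene carbon, the fully substituted terminus bonds to the formyl-bearing carbon, and the distal Me2C=C bond stays behind as the exocyclic isopropylidene. The closest known reaction types are the oxazaborolidinium-catalysed enantioselective Diels–Alder reaction of 2-enals with acyclic dienes, Lewis-acid-promoted cycloadditions of allenyl carbonyl compounds at their conjugated bond, and quaternary-carbon-forming Diels–Alder reactions of 2-methyl-1-vinylcycloalkenes. The cyclohexene ring is closed by an intermolecular suprafacial–suprafacial [4+2] cycloaddition in which both ring bonds form in one transition state. The relative configuration of the quaternary carbon and the adjacent CH follows from the (Z) diene geometry (indolylmethyl inside, methyl outside) combined with the endo orientation of the formyl group, which places CHO cis to the ring methyl; the absolute configuration is set by the catalyst, whose aryl group shields one face of the bound s-trans enal. The step needs regioselectivity, secured by matching the most electrophilic central allene carbon with the unhindered, most nucleophilic CH2 terminus (tertiary allyl cation character develops at the other end), endo selectivity, helped by secondary overlap and by the small methyl rather than the indolylmethyl group lying next to the formyl group, and chemoselectivity, secured by conjugation of only one allene bond with the aldehyde and by the Boc group, which should keep the indole out of Friedel–Crafts or conjugate addition.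

Step 9
Reactants: 15 tert-butyl 3-{[(1S,6R)-6-formyl-1,2-dimethyl-5-(propan-2-ylidene)cyclohex-2-en-1-yl]methyl}-1H-indole-1-carboxylate
Product: 16 methyl (2E)-3-[(1R,2S)-2-{[1-(tert-butoxycarbonyl)-1H-indol-3-yl]methyl}-2,3-dimethyl-6-(propan-2-ylidene)cyclohex-3-en-1-yl]prop-2-enoate
Conditions: Ph3P=CHCO2Me, PhMe, 60–80 °C
Reagents that add atoms: methyl (triphenylphosphoranylidene)acetate, COC(=O)C=P(c1ccccc1)(c1ccccc1)c1ccccc1
Why: Wittig olefination with a stabilised, weakly basic ylide adds the two missing chain carbons and should neither epimerise the α-stereocentre nor move the β,γ-double bond into conjugation.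

Step 10
Reactants: 16 methyl (2E)-3-[(1R,2S)-2-{[1-(tert-butoxycarbonyl)-1H-indol-3-yl]methyl}-2,3-dimethyl-6-(propan-2-ylidene)cyclohex-3-en-1-yl]prop-2-enoate
Product: 17 methyl 3-[(1S,2R,3R)-2-{[1-(tert-butoxycarbonyl)-1H-indol-3-yl]methyl}-2,3-dimethyl-6-(propan-2-ylidene)cyclohexyl]propanoate
Conditions: H2 (1 atm), PtO2 (5 mol %), EtOAc, rt; stopped after uptake of 2 equiv
Reagents that add atoms: none
Why: Heterogeneous syn-hydrogenation should reduce the conjugated and the trisubstituted ring C=C bonds but not the tetrasubstituted isopropylidene, with H2 delivered to the ring alkene anti to the pseudoaxial indolylmethyl group on the neighbouring quaternary carbon, which sets the CH(CH3) centre with methyl cis to indolylmethyl.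

Step 11
Reactants: 17 methyl 3-[(1S,2R,3R)-2-{[1-(tert-butoxycarbonyl)-1H-indol-3-yl]methyl}-2,3-dimethyl-6-(propan-2-ylidene)cyclohexyl]propanoate
Product: 19 suaveolindole, via lithium carboxylate 18 (not isolated)
Conditions: LiOH, THF–MeOH–H2O, 50 °C; then 1 M HCl to pH 3–4, 0 °C
Reagents that add atoms: lithium hydroxide, [Li+].[OH-]
Why: Saponification of the methyl ester, in which the same base should also cleave the base-labile indole N-Boc carbamate, so that one operation frees both the acid and the N–H.

Compound list
1 | 2,3-dimethylmaleic anhydride | CC1=C(C)C(=O)OC1=O | starting material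
2 | sodium (2Z)-4-hydroxy-2,3-dimethylbut-2-enoate | [Na+].[O-]C(=O)/C(C)=C(C)\CO | intermediate (not isolated)
3 | 3,4-dimethylfuran-2(5H)-one | CC1=C(C)C(=O)OC1 | intermediate
4 | 3,4-dimethyl-2,5-dihydrofuran-2-ol (racemic) | CC1=C(C)C(O)OC1 | intermediate
5 | (2Z)-4-hydroxy-2,3-dimethylbut-2-enal | O=C/C(C)=C(C)\CO | intermediate (not isolated)
6 | (2Z)-2,3-dimethylpenta-2,4-dien-1-ol | C=C/C(C)=C(C)\CO | intermediate
7 | (3Z)-5-bromo-3,4-dimethylpenta-1,3-diene | C=C/C(C)=C(C)\CBr | intermediate
8 | indole | c1ccc2[nH]ccc2c1 | starting material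
9 | indol-1-ylmagnesium bromide | Br[Mg]n1ccc2ccccc12 | intermediate (not isolated)
10 | 3-[(2Z)-2,3-dimethylpenta-2,4-dien-1-yl]-1H-indole | C=C/C(C)=C(C)\Cc1c[nH]c2ccccc12 | intermediate
11 | tert-butyl 3-[(2Z)-2,3-dimethylpenta-2,4-dien-1-yl]-1H-indole-1-carboxylate | C=C/C(C)=C(C)\Cc1cn(C(=O)OC(C)(C)C)c2ccccc12 | intermediate
12 | 3-methylbuta-1,2-diene | CC(C)=C=C | starting material
13 | (3-methylbuta-1,2-dien-1-yl)lithium | [Li]C=C=C(C)C | intermediate (not isolated)
14 | 4-methylpenta-2,3-dienal | CC(C)=C=CC=O | intermediate
15 | tert-butyl 3-{[(1S,6R)-6-formyl-1,2-dimethyl-5-(propan-2-ylidene)cyclohex-2-en-1-yl]methyl}-1H-indole-1-carboxylate | CC(C)=C1CC=C(C)[C@@](C)(Cc2cn(C(=O)OC(C)(C)C)c3ccccc23)[C@@H]1C=O | intermediate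
16 | methyl (2E)-3-[(1R,2S)-2-{[1-(tert-butoxycarbonyl)-1H-indol-3-yl]methyl}-2,3-dimethyl-6-(propan-2-ylidene)cyclohex-3-en-1-yl]prop-2-enoate | CC(C)=C1CC=C(C)[C@@](C)(Cc2cn(C(=O)OC(C)(C)C)c3ccccc23)[C@@H]1/C=C/C(=O)OC | intermediate
17 | methyl 3-[(1S,2R,3R)-2-{[1-(tert-butoxycarbonyl)-1H-indol-3-yl]methyl}-2,3-dimethyl-6-(propan-2-ylidene)cyclohexyl]propanoate | CC(C)=C1CC[C@@H](C)[C@@](C)(Cc2cn(C(=O)OC(C)(C)C)c3ccccc23)[C@@H]1CCC(=O)OC | intermediate
18 | lithium 3-[(1S,2R,3R)-2-(1H-indol-3-ylmethyl)-2,3-dimethyl-6-(propan-2-ylidene)cyclohexyl]propanoate | [Li+].CC(C)=C1CC[C@@H](C)[C@@](C)(Cc2c[nH]c3ccccc23)[C@@H]1CCC(=O)[O-] | intermediate (not isolated)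
19 | suaveolindole, 3-[(1S,2R,3R)-2-(1H-indol-3-ylmethyl)-2,3-dimethyl-6-(propan-2-ylidene)cyclohexyl]propanoic acid | CC(C)=C1CC[C@@H](C)[C@@](C)(Cc2c[nH]c3ccccc23)[C@@H]1CCC(=O)O | target

Total step count: 11
Longest linear sequence: 10 steps (steps 1–6 and 8–11); step 7 is a one-step side branch.

Steps most likely to fail

1. Step 8. The (Z) substituent on the diene terminus disfavours the s-cis conformer, so the cycloaddition may be too slow at temperatures where the catalyst controls the face. The Lewis acid may instead ionise the electron-rich diene and cyclise it onto the indole, a strongly asynchronous bond formation may erode the endo and facial selectivity, and the allenal may oligomerise. The fallback replaces catalyst control by a covalently bound oxazolidinone auxiliary on a cationic aluminium chelate, a stronger dienophile with a predictable shielded face. It sets out from 12 (through 13) and 11 and returns at 15. Allenyllithium 13 is quenched with CO2 to give 4-methylpenta-2,3-dienoic acid F1. Activation as the pivaloyl mixed anhydride (t-BuCOCl, Et3N) and acylation of lithiated (4S)-4-benzyl-1,3-oxazolidin-2-one should give (4S)-4-benzyl-3-(4-methylpenta-2,3-dienoyl)-1,3-oxazolidin-2-one F2. With Et2AlCl (1.4 equiv, CH2Cl2, −78 to −30 °C) the chelated s-cis imide should add 11 endo, on the face anti to the benzyl group, to give (4S)-4-benzyl-3-{[(1R,2S)-2-{[1-(tert-butoxycarbonyl)-1H-indol-3-yl]methyl}-2,3-dimethyl-6-(propan-2-ylidene)cyclohex-3-en-1-yl]carbonyl}-1,3-oxazolidin-2-one F3. LiBH4 (THF, 1 equiv H2O, 0 °C) should release the auxiliary and give tert-butyl 3-{[(1S,6R)-6-(hydroxymethyl)-1,2-dimethyl-5-(propan-2-ylidene)cyclohex-2-en-1-yl]methyl}-1H-indole-1-carboxylate F4, and Dess–Martin oxidation returns aldehyde 15.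

2. Step 10. On the metal surface the isopropylidene may migrate into the ring and then be reduced, the hindered ring alkene may resist reduction, or hydrogen may arrive from the wrong face. The fallback separates the two reductions and sets the CH(CH3) centre by hydrogen-atom transfer instead of surface syn-addition. It sets out from 16 and returns at 17. Conjugate reduction with [(Ph3P)CuH]6 (PhMe, rt) should give methyl 3-[(1R,2S)-2-{[1-(tert-butoxycarbonyl)-1H-indol-3-yl]methyl}-2,3-dimethyl-6-(propan-2-ylidene)cyclohex-3-en-1-yl]propanoate F5. Radical hydrogenation of F5 (Mn(dpm)3 with dpm = 2,2,6,6-tetramethylheptane-3,5-dionate, PhSiH3, t-BuOOH, i-PrOH, rt) passes through the tertiary ring radical, which should take up hydrogen so that the methyl group ends equatorial and cis to the indolylmethyl group, giving 17; the more hindered tetrasubstituted alkene is expected to react more slowly.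

3. Step 5. The indole nucleophile may attack the remote vinyl terminus of the pentadienyl bromide, the bromide may ionise and lose its alkene geometry, or nitrogen may be alkylated. The fallback introduces the vinyl group only after the indole, so that no pentadienyl electrophile is used. It sets out from 8 (through 9), uses commercial ethyl 2-methyl-3-oxobutanoate and returns at 11. Chelation-controlled enol triflation (NaH, PhNTf2, THF, 0 °C) should give ethyl (2Z)-2-methyl-3-{[(trifluoromethyl)sulfonyl]oxy}but-2-enoate F6. Reduction with i-Bu2AlH (CH2Cl2, −78 °C) gives (2Z)-4-hydroxy-3-methylbut-2-en-2-yl trifluoromethanesulfonate F7, and Appel bromination (CBr4, PPh3) gives (2Z)-4-bromo-3-methylbut-2-en-2-yl trifluoromethanesulfonate F8. Alkylation of indolylmagnesium bromide 9 with this simple allylic bromide should give (2Z)-4-(1H-indol-3-yl)-3-methylbut-2-en-2-yl trifluoromethanesulfonate F9. Boc protection (Boc2O, 4-(dimethylamino)pyridine) gives tert-butyl 3-[(2Z)-2-methyl-3-{[(trifluoromethyl)sulfonyl]oxy}but-2-en-1-yl]-1H-indole-1-carboxylate F10. Stille coupling with tributyl(vinyl)stannane (Pd(PPh3)4, LiCl, THF, 65 °C) proceeds with retention of alkene geometry and returns diene 11.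

Further compounds
F1 | step 8 | 4-methylpenta-2,3-dienoic acid | CC(C)=C=CC(=O)O
F2 | step 8 | (4S)-4-benzyl-3-(4-methylpenta-2,3-dienoyl)-1,3-oxazolidin-2-one | CC(C)=C=CC(=O)N1[C@@H](Cc2ccccc2)COC1=O
F3 | step 8 | (4S)-4-benzyl-3-{[(1R,2S)-2-{[1-(tert-butoxycarbonyl)-1H-indol-3-yl]methyl}-2,3-dimethyl-6-(propan-2-ylidene)cyclohex-3-en-1-yl]carbonyl}-1,3-oxazolidin-2-one | CC(C)=C1CC=C(C)[C@@](C)(Cc2cn(C(=O)OC(C)(C)C)c3ccccc23)[C@@H]1C(=O)N1[C@@H](Cc2ccccc2)COC1=O
F4 | step 8 | tert-butyl 3-{[(1S,6R)-6-(hydroxymethyl)-1,2-dimethyl-5-(propan-2-ylidene)cyclohex-2-en-1-yl]methyl}-1H-indole-1-carboxylate | CC(C)=C1CC=C(C)[C@@](C)(Cc2cn(C(=O)OC(C)(C)C)c3ccccc23)[C@@H]1CO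
F5 | step 10 | methyl 3-[(1R,2S)-2-{[1-(tert-butoxycarbonyl)-1H-indol-3-yl]methyl}-2,3-dimethyl-6-(propan-2-ylidene)cyclohex-3-en-1-yl]propanoate | CC(C)=C1CC=C(C)[C@@](C)(Cc2cn(C(=O)OC(C)(C)C)c3ccccc23)[C@@H]1CCC(=O)OC
F6 | step 5 | ethyl (2Z)-2-methyl-3-{[(trifluoromethyl)sulfonyl]oxy}but-2-enoate | CCOC(=O)/C(C)=C(C)\OS(=O)(=O)C(F)(F)F
F7 | step 5 | (2Z)-4-hydroxy-3-methylbut-2-en-2-yl trifluoromethanesulfonate | OC/C(C)=C(C)\OS(=O)(=O)C(F)(F)F
F8 | step 5 | (2Z)-4-bromo-3-methylbut-2-en-2-yl trifluoromethanesulfonate | BrC/C(C)=C(C)\OS(=O)(=O)C(F)(F)F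
F9 | step 5 | (2Z)-4-(1H-indol-3-yl)-3-methylbut-2-en-2-yl trifluoromethanesulfonate | FC(F)(F)S(=O)(=O)O/C(C)=C(C)\Cc1c[nH]c2ccccc12
F10 | step 5 | tert-butyl 3-[(2Z)-2-methyl-3-{[(trifluoromethyl)sulfonyl]oxy}but-2-en-1-yl]-1H-indole-1-carboxylate | FC(F)(F)S(=O)(=O)O/C(C)=C(C)\Cc1cn(C(=O)OC(C)(C)C)c2ccccc12
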